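The route rests on the C2–C3 bond of the cyclopentane (daucane numbering): the acetoxy-bearing CH beside the quaternary C1 and the ring CH2. It is formed by a chelation-controlled intramolecular Hosomi–Sakurai reaction. A 2-(silylmethyl)vinyl group on C5 of a monocyclic cycloheptenone attacks the aldehyde on C1; this closes the trans-fused five-membered ring, sets the C2 carbinol and leaves a methylidene as latent C4 ketone. The step exploits the 1,3-dioxygenated C2–C3–C4 array flanking the quaternary ring-fusion carbon. The precursor comes from an enantiopure 4-silyloxycyclohepta-2,6-dienone by anti conjugate addition, hydroxymethylation and oxidation.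

Key step: step 10

Remark: ring carbons carry daucane locants throughout (C1 quaternary carbon with the angular methyl; C2 CH–OAc and C3 CH2 of the five-membered ring; C4 the isopropyl carbinol carbon; C5 ring-fusion CH; C6 CH–O-angeloyl; C7 CH2; C8/C9 epoxide carbons; C10 CH–OAc of the seven-membered ring). β is the face of the angular methyl group, α the opposite face.

Step 1
Reactants: 1 2-methylpropene; 2 ethyl glyoxylate
Product: 3 ethyl (2S)-2-hydroxy-4-methylpent-4-enoate
Conditions: (S)-BINOL/TiCl2(OiPr)2 (10 mol %), 4 Å MS, CH2Cl2, −30 °C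
Reagents that add atoms: none
Why: Mikami asymmetric glyoxylate–ene reaction, in which the BINOL–titanium Lewis acid binds the glyoxylate and exposes one aldehyde face, so that the (S) ligand should give the (S) carbinol (future C6), following the known (R)-ligand-to-(R)-ester correlation.

Step 2
Reactants: 3 ethyl (2S)-2-hydroxy-4-methylpent-4-enoate
Product: 4 ethyl (2S)-2-[(tert-butyldimethylsilyl)oxy]-4-methylpent-4-enoate
Conditions: TBSCl, imidazole, DMF, rt
Reagents that add atoms: tert-butyldimethylsilyl chloride, CC(C)(C)[Si](C)(C)Cl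
Why: Standard imidazole-promoted silylation of a secondary alcohol, which does not touch the stereocentre.

Step 3
Reactants: 4 ethyl (2S)-2-[(tert-butyldimethylsilyl)oxy]-4-methylpent-4-enoate
Product: 5 (2S)-2-[(tert-butyldimethylsilyl)oxy]-4-methylpent-4-enal
Conditions: iBu2AlH (1.05 equiv), CH2Cl2, −78 °C; aq KNa tartrate
Reagents that add atoms: none
Why: Partial ester reduction through the aluminium hemiacetal that is stable at −78 °C, conditions under which α-silyloxy aldehydes keep their configuration.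

Step 4
Reactants: 5 (2S)-2-[(tert-butyldimethylsilyl)oxy]-4-methylpent-4-enal
Product: 6 ethyl (2Z,4S)-4-[(tert-butyldimethylsilyl)oxy]-2,6-dimethylhepta-2,6-dienoate
Conditions: (CF3CH2O)2P(O)CH(CH3)CO2Et, KN(SiMe3)2, 18-crown-6, THF, −78 °C
Reagents that add atoms: ethyl 2-[bis(2,2,2-trifluoroethoxy)phosphoryl]propanoate, CCOC(=O)C(C)P(=O)(OCC(F)(F)F)OCC(F)(F)F
Why: Still–Gennari variant of the Horner–Wadsworth–Emmons reaction, whose fast kinetic elimination should give the (Z)-trisubstituted enoate and so place the future C10 carbonyl cis to C6 as the ring requires.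

Step 5
Reactants: 6 ethyl (2Z,4S)-4-[(tert-butyldimethylsilyl)oxy]-2,6-dimethylhepta-2,6-dienoate
Product: 7 (2Z,4S)-4-[(tert-butyldimethylsilyl)oxy]-N-methoxy-N,2,6-trimethylhepta-2,6-dienamide
Conditions: MeNH(OMe)·HCl, iPrMgCl, THF, −20 → 0 °C
Reagents that add atoms: N,O-dimethylhydroxylamine hydrochloride, CNOC.Cl
Why: Weinreb amide formation by aminolysis of the ester with the chloromagnesium amide, which leaves the alkene geometry and the stereocentre untouched.

Step 6
Reactants: 7 (2Z,4S)-4-[(tert-butyldimethylsilyl)oxy]-N-methoxy-N,2,6-trimethylhepta-2,6-dienamide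
Product: 8 (4Z,6S)-6-[(tert-butyldimethylsilyl)oxy]-4,8-dimethylnona-1,4,8-trien-3-one
Conditions: CH2=CHMgBr, THF, −78 → 0 °C; cold aq HCl quench
Reagents that add atoms: vinylmagnesium bromide, C=C[Mg]Br
Why: Weinreb ketone synthesis, in which the chelated tetrahedral adduct prevents over-addition and the acidic quench protonates the released amine before it can add to the vinyl ketone.

Step 7
Reactants: 8 (4Z,6S)-6-[(tert-butyldimethylsilyl)oxy]-4,8-dimethylnona-1,4,8-trien-3-one
Product: 9 (4S)-4-[(tert-butyldimethylsilyl)oxy]-2,6-dimethylcyclohepta-2,6-dien-1-one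
Conditions: second-generation Grubbs catalyst (5 mol %), CH2Cl2 (0.005 M), 40 °C
Reagents that add atoms: none
Why: Ring-closing metathesis of the vinyl ketone with the 1,1-disubstituted alkene, preorganised by the cis C1=C5 alkene and driven by loss of ethene, should give the seven-membered ring with the trisubstituted C8=C9 enone.

Step 8
Reactants: 9 (4S)-4-[(tert-butyldimethylsilyl)oxy]-2,6-dimethylcyclohepta-2,6-dien-1-one
Product: 11 (2R,3R,4S)-4-[(tert-butyldimethylsilyl)oxy]-2-(hydroxymethyl)-2,6-dimethyl-3-[3-(trimethylsilyl)prop-1-en-2-yl]cyclohept-6-en-1-one, via bromomagnesium enolate 10 (not isolated)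
Conditions: CH2=C(CH2SiMe3)MgBr [from 2-bromo-3-(trimethylsilyl)propene, Mg] (1.5 equiv), CuBr·SMe2 (0.2 equiv), THF, −78 → −40 °C; then CH2O (gas, from paraformaldehyde), −78 °C; aq NH4Cl
Reagents that add atoms: [3-(trimethylsilyl)prop-1-en-2-yl]magnesium bromide, C=C(C[Si](C)(C)C)[Mg]Br; formaldehyde, C=O
Why: Copper-catalysed conjugate addition of the Grignard reagent to the β-unsubstituted enone terminus C5, anti to the neighbouring 6-silyloxy group, followed by aldol trapping of the magnesium enolate with formaldehyde anti to the new C5 substituent (conjugate addition–hydroxymethylation), should set C5 and the quaternary C1 with the hydroxymethyl and C5 branches trans.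

Step 9
Reactants: 11 (2R,3R,4S)-4-[(tert-butyldimethylsilyl)oxy]-2-(hydroxymethyl)-2,6-dimethyl-3-[3-(trimethylsilyl)prop-1-en-2-yl]cyclohept-6-en-1-one
Product: 12 (1R,6S,7R)-6-[(tert-butyldimethylsilyl)oxy]-1,4-dimethyl-2-oxo-7-[3-(trimethylsilyl)prop-1-en-2-yl]cyclohept-3-ene-1-carbaldehyde
Conditions: Dess–Martin periodinane, NaHCO3, CH2Cl2, 0 °C
Reagents that add atoms: none
Why: Buffered Dess–Martin oxidation of the neopentyl primary alcohol should give the aldehyde, which cannot enolise at the quaternary C1 and is used at once.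

Step 10
Reactants: 12 (1R,6S,7R)-6-[(tert-butyldimethylsilyl)oxy]-1,4-dimethyl-2-oxo-7-[3-(trimethylsilyl)prop-1-en-2-yl]cyclohept-3-ene-1-carbaldehyde
Product: 13 6α-[(tert-butyldimethylsilyl)oxy]-2α-hydroxy-1β,8-dimethyl-4-methylidene-5αH-bicyclo[5.3.0]dec-8-en-10-one (daucane locants)
Conditions: SnCl4 (1.1 equiv), CH2Cl2, −78 °C; aq NaHCO3
Reagents that add atoms: none
Why: SnCl4 ties the aldehyde and the C10 carbonyl of 12 into a six-membered chelate, and the CH2 terminus (C3) of the 2-substituted allylsilane on C5 attacks the activated aldehyde carbon C2 in an anti SE2′ sense, the β-silyl cation then losing Me3SiCl to leave the 4-methylidene group. The closest known reaction is the intramolecular Hosomi–Sakurai allylation used in 2-(silylmethyl)allyl methylenecyclopentane annulations. The cyclopentane closes in a 5-exo-trig mode at the carbonyl (the allylsilane π bond lies inside the new ring, as in those annulations) and is trans-fused because the aldehyde and the C5 side chain are trans on the cycloheptenone. C2 is the only new stereocentre and is controlled by the chelate: the aldehyde oxygen is held syn to the C10 carbonyl, the tethered nucleophile can only reach the face turned toward C5, and this should give the 2α alcohol (oxygen anti to the angular methyl). The step needs selectivity for the aldehyde over 1,2- or 1,4-allylation of the enone, which the higher electrophilicity of the chelated aldehyde, the five-membered transition state and the β,β-disubstitution of C8 should secure.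

Step 11
Reactants: 13 6α-[(tert-butyldimethylsilyl)oxy]-2α-hydroxy-1β,8-dimethyl-4-methylidene-5αH-bicyclo[5.3.0]dec-8-en-10-one
Product: 15 6α-[(tert-butyldimethylsilyl)oxy]-1β,8-dimethyl-4-methylidene-5αH-bicyclo[5.3.0]dec-8-ene-2α,10α-diol (daucane locants), via diethylboron chelate 14 (not isolated)
Conditions: Et2BOMe (1.2 equiv), THF–MeOH 4:1, −78 °C; then NaBH4; AcOH, MeOH evaporation
Reagents that add atoms: none
Why: Narasaka–Prasad reduction, in which the C2 oxygen and the C10 carbonyl are held in a boron chelate and external hydride adds axially to it (1,2-reduction of the enone), should give the syn-1,3-diol and thus the 10α alcohol.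

Step 12
Reactants: 15 6α-[(tert-butyldimethylsilyl)oxy]-1β,8-dimethyl-4-methylidene-5αH-bicyclo[5.3.0]dec-8-ene-2α,10α-diol
Product: 16 6α-[(tert-butyldimethylsilyl)oxy]-8α,9α-epoxy-1β,8β-dimethyl-4-methylidene-5αH-bicyclo[5.3.0]decane-2α,10α-diol (daucane locants)
Conditions: VO(acac)2 (5 mol %), tBuOOH (1.1 equiv), CH2Cl2, 0 °C
Reagents that add atoms: tert-butyl hydroperoxide, CC(C)(C)OO
Why: Vanadium-catalysed hydroxyl-directed epoxidation, in which the allylic 10α-OH should deliver oxygen to the α face of the electron-rich C8=C9 alkene much faster than the 2-OH can direct attack on the homoallylic exocyclic alkene.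

Step 13
Reactants: 16 6α-[(tert-butyldimethylsilyl)oxy]-8α,9α-epoxy-1β,8β-dimethyl-4-methylidene-5αH-bicyclo[5.3.0]decane-2α,10α-diol
Product: 18 6α-[(tert-butyldimethylsilyl)oxy]-8α,9α-epoxy-2α,10α-dihydroxy-1β,8β-dimethyl-5αH-bicyclo[5.3.0]decan-4-one (daucane locants), via ozonide 17 (not isolated)
Conditions: O3, CH2Cl2, −78 °C; then PPh3, −78 °C → rt
Reagents that add atoms: ozone, O=[O+][O-]
Why: Ozonolysis of the only remaining alkene with reductive work-up should unveil the C4 ketone, while epoxide, alcohols and silyl ether are inert.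

Step 14
Reactants: 18 6α-[(tert-butyldimethylsilyl)oxy]-8α,9α-epoxy-2α,10α-dihydroxy-1β,8β-dimethyl-5αH-bicyclo[5.3.0]decan-4-one
Product: 19 6α-[(tert-butyldimethylsilyl)oxy]-8α,9α-epoxy-5αH-daucane-2α,4β,10α-triol
Conditions: iPrMgCl (4 equiv), CeCl3 (4 equiv, anhydrous), THF, −78 °C
Reagents that add atoms: isopropylmagnesium chloride, CC(C)[Mg]Cl
Why: Organocerium 1,2-addition, in which the weakly basic isopropylcerium reagent should attack the cyclopentanone from the α face (which carries only H-5 and the metal-bound 2-oxygen, the β face being screened by the angular methyl), giving the 4β tertiary alcohol.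

Step 15
Reactants: 19 6α-[(tert-butyldimethylsilyl)oxy]-8α,9α-epoxy-5αH-daucane-2α,4β,10α-triol
Product: 20 2α,10α-diacetoxy-6α-[(tert-butyldimethylsilyl)oxy]-8α,9α-epoxy-5αH-daucan-4β-ol
Conditions: Ac2O, pyridine, DMAP (cat.), CH2Cl2, rt
Reagents that add atoms: acetic anhydride, CC(=O)OC(C)=O
Why: DMAP-catalysed acetylation should esterify the two secondary alcohols and leave the hindered tertiary 4-OH free.

Step 16
Reactants: 20 2α,10α-diacetoxy-6α-[(tert-butyldimethylsilyl)oxy]-8α,9α-epoxy-5αH-daucan-4β-ol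
Product: 21 2α,10α-diacetoxy-8α,9α-epoxy-5αH-daucane-4β,6α-diol
Conditions: Bu4NF, AcOH (1:1), THF, 0 °C → rt
Reagents that add atoms: none
Why: Fluoride desilylation buffered with acetic acid should free the 6-OH without acetate migration or epoxide opening.

Step 17
Reactants: 21 2α,10α-diacetoxy-8α,9α-epoxy-5αH-daucane-4β,6α-diol
Product: 22 2α,10α-diacetoxy-6α-[(Z)-2-methylbut-2-enoyloxy]-8α,9α-epoxy-5αH-daucan-4β-ol (CNP0170993.1)
Conditions: angelic acid, 2,4,6-trichlorobenzoyl chloride, Et3N, toluene, rt; then 21, 80 °C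
Reagents that add atoms: angelic acid, C/C=C(/C)C(=O)O
Why: Yamaguchi-type mixed-anhydride esterification without DMAP should acylate the only secondary alcohol and keep the (Z) geometry of the angelate, the tertiary 4-OH being unreactive.

Compound list
1 | 2-methylpropene | C=C(C)C | starting material
2 | ethyl glyoxylate | CCOC(=O)C=O | starting material
3 | ethyl (2S)-2-hydroxy-4-methylpent-4-enoate | C=C(C)C[C@H](O)C(=O)OCC | intermediate
4 | ethyl (2S)-2-[(tert-butyldimethylsilyl)oxy]-4-methylpent-4-enoate | C=C(C)C[C@H](O[Si](C)(C)C(C)(C)C)C(=O)OCC | intermediate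
5 | (2S)-2-[(tert-butyldimethylsilyl)oxy]-4-methylpent-4-enal | C=C(C)C[C@H](O[Si](C)(C)C(C)(C)C)C=O | intermediate
6 | ethyl (2Z,4S)-4-[(tert-butyldimethylsilyl)oxy]-2,6-dimethylhepta-2,6-dienoate | CCOC(=O)/C(C)=C\[C@@H](O[Si](C)(C)C(C)(C)C)CC(C)=C | intermediate
7 | (2Z,4S)-4-[(tert-butyldimethylsilyl)oxy]-N-methoxy-N,2,6-trimethylhepta-2,6-dienamide | CON(C)C(=O)/C(C)=C\[C@@H](O[Si](C)(C)C(C)(C)C)CC(C)=C | intermediate
8 | (4Z,6S)-6-[(tert-butyldimethylsilyl)oxy]-4,8-dimethylnona-1,4,8-trien-3-one | C=CC(=O)/C(C)=C\[C@@H](O[Si](C)(C)C(C)(C)C)CC(C)=C | intermediate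
9 | (4S)-4-[(tert-butyldimethylsilyl)oxy]-2,6-dimethylcyclohepta-2,6-dien-1-one | O=C1C=C(C)C[C@H](O[Si](C)(C)C(C)(C)C)C=C1C | intermediate
10 | bromomagnesium enolate of the C5 conjugate adduct (not isolated) | CC(C)(C)[Si](C)(C)O[C@H]1CC(C)=CC(O[Mg]Br)=C(C)[C@@H]1C(=C)C[Si](C)(C)C | intermediate
11 | (2R,3R,4S)-4-[(tert-butyldimethylsilyl)oxy]-2-(hydroxymethyl)-2,6-dimethyl-3-[3-(trimethylsilyl)prop-1-en-2-yl]cyclohept-6-en-1-one | CC(C)(C)[Si](C)(C)O[C@H]1CC(C)=CC(=O)[C@@](C)(CO)[C@@H]1C(=C)C[Si](C)(C)C | intermediate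
12 | (1R,6S,7R)-6-[(tert-butyldimethylsilyl)oxy]-1,4-dimethyl-2-oxo-7-[3-(trimethylsilyl)prop-1-en-2-yl]cyclohept-3-ene-1-carbaldehyde | CC(C)(C)[Si](C)(C)O[C@H]1CC(C)=CC(=O)[C@@](C)(C=O)[C@@H]1C(=C)C[Si](C)(C)C | intermediate
13 | 6α-[(tert-butyldimethylsilyl)oxy]-2α-hydroxy-1β,8-dimethyl-4-methylidene-5αH-bicyclo[5.3.0]dec-8-en-10-one (daucane locants) | CC(C)(C)[Si](C)(C)O[C@H]1CC(C)=CC(=O)[C@@]2(C)[C@@H](O)CC(=C)[C@H]12 | intermediate
14 | diethylboron chelate of 13 (2-O-diethylborinate bound to the C10 carbonyl; not isolated) | CC(C)(C)[Si](C)(C)O[C@H]1CC(C)=CC(=O)[C@@]2(C)[C@@H](OB(CC)CC)CC(=C)[C@H]12 | intermediate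
15 | 6α-[(tert-butyldimethylsilyl)oxy]-1β,8-dimethyl-4-methylidene-5αH-bicyclo[5.3.0]dec-8-ene-2α,10α-diol (daucane locants) | CC(C)(C)[Si](C)(C)O[C@H]1CC(C)=C[C@@H](O)[C@@]2(C)[C@@H](O)CC(=C)[C@H]12 | intermediate
16 | 6α-[(tert-butyldimethylsilyl)oxy]-8α,9α-epoxy-1β,8β-dimethyl-4-methylidene-5αH-bicyclo[5.3.0]decane-2α,10α-diol (daucane locants) | CC(C)(C)[Si](C)(C)O[C@H]1C[C@@]2(C)O[C@H]2[C@@H](O)[C@@]2(C)[C@@H](O)CC(=C)[C@H]12 | intermediate
17 | spiro ozonide (1,2,4-trioxolane at C4) of 16 (not isolated) | CC(C)(C)[Si](C)(C)O[C@H]1C[C@@]2(C)O[C@H]2[C@@H](O)[C@@]2(C)[C@@H](O)CC3(OCOO3)[C@H]12 | intermediate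
18 | 6α-[(tert-butyldimethylsilyl)oxy]-8α,9α-epoxy-2α,10α-dihydroxy-1β,8β-dimethyl-5αH-bicyclo[5.3.0]decan-4-one (daucane locants) | CC(C)(C)[Si](C)(C)O[C@H]1C[C@@]2(C)O[C@H]2[C@@H](O)[C@@]2(C)[C@@H](O)CC(=O)[C@H]12 | intermediate
19 | 6α-[(tert-butyldimethylsilyl)oxy]-8α,9α-epoxy-5αH-daucane-2α,4β,10α-triol | CC(C)(C)[Si](C)(C)O[C@H]1C[C@@]2(C)O[C@H]2[C@@H](O)[C@@]2(C)[C@@H](O)C[C@@](O)(C(C)C)[C@H]12 | intermediate
20 | 2α,10α-diacetoxy-6α-[(tert-butyldimethylsilyl)oxy]-8α,9α-epoxy-5αH-daucan-4β-ol | CC(C)(C)[Si](C)(C)O[C@H]1C[C@@]2(C)O[C@H]2[C@@H](OC(C)=O)[C@@]2(C)[C@@H](OC(C)=O)C[C@@](O)(C(C)C)[C@H]12 | intermediate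
21 | 2α,10α-diacetoxy-8α,9α-epoxy-5αH-daucane-4β,6α-diol | O[C@H]1C[C@@]2(C)O[C@H]2[C@@H](OC(C)=O)[C@@]2(C)[C@@H](OC(C)=O)C[C@@](O)(C(C)C)[C@H]12 | intermediate
22 | 2α,10α-diacetoxy-6α-[(Z)-2-methylbut-2-enoyloxy]-8α,9α-epoxy-5αH-daucan-4β-ol (CNP0170993.1) | C/C=C(/C)C(=O)O[C@H]1C[C@@]2(C)O[C@H]2[C@@H](OC(C)=O)[C@@]2(C)[C@@H](OC(C)=O)C[C@@](O)(C(C)C)[C@H]12 | target

Total step count: 17. Longest linear sequence: 17 steps (from 1 and 2).

Steps most likely to fail

Step 8: the fully substituted magnesium enolate may be protonated, or lose formaldehyde again by retro-aldol, before work-up, and base-induced β-elimination of the silyloxy group toward a tropone can compete. The fallback sets out from 9. The same Grignard reagent is added with CuBr·SMe2 and Me3SiCl (THF, −78 °C), so that the enolate is captured as the isolable trimethylsilyl enol ether of the C5 adduct F1. Lewis-acid-catalysed Mukaiyama-type hydroxymethylation of it with aqueous formaldehyde and Sc(OTf)3 in THF at room temperature then comes back to the route at 11.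

Step 10: facial selectivity at C2 can erode if the aldehyde reacts outside the tin chelate, and protodesilylation or conjugate allylation of the enone can take over. The fallback sets out from 12. Bromodesilylation with N-bromosuccinimide (CH2Cl2, −78 °C) converts the allylsilane into the allylic bromide (1R,6S,7R)-7-(3-bromoprop-1-en-2-yl)-6-[(tert-butyldimethylsilyl)oxy]-1,4-dimethyl-2-oxocyclohept-3-ene-1-carbaldehyde F2. A Nozaki–Hiyama allylation with CrCl2 in THF, which is selective for aldehydes and runs through a closed chromium-bound transition state, then forms the same C2–C3 bond and comes back at 13.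

Step 14: the branched reagent may enolise the ketone or reduce it by β-hydride transfer, and the metal alkoxide at O-2 may trigger retro-aldol ring opening. The fallback sets out from 18. Prop-1-en-2-ylmagnesium bromide with CeCl3 (THF, −78 °C), an sp2 reagent without β-hydrogens, should give the isopropenyl carbinol 6α-[(tert-butyldimethylsilyl)oxy]-8α,9α-epoxy-5αH-dauc-11-ene-2α,4β,10α-triol F3. Hydrogenation of its only alkene (H2, PtO2, EtOAc) comes back at 19.

Further compounds
F1 | step 8 | trimethylsilyl enol ether of the C5 conjugate adduct (6α-OTBS; C5 branch trans to it; C10–OSiMe3) | CC(C)(C)[Si](C)(C)O[C@H]1CC(C)=CC(O[Si](C)(C)C)=C(C)[C@@H]1C(=C)C[Si](C)(C)C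
F2 | step 10 | (1R,6S,7R)-7-(3-bromoprop-1-en-2-yl)-6-[(tert-butyldimethylsilyl)oxy]-1,4-dimethyl-2-oxocyclohept-3-ene-1-carbaldehyde | CC(C)(C)[Si](C)(C)O[C@H]1CC(C)=CC(=O)[C@@](C)(C=O)[C@@H]1C(=C)CBr
F3 | step 14 | 6α-[(tert-butyldimethylsilyl)oxy]-8α,9α-epoxy-5αH-dauc-11-ene-2α,4β,10α-triol | CC(C)(C)[Si](C)(C)O[C@H]1C[C@@]2(C)O[C@H]2[C@@H](O)[C@@]2(C)[C@@H](O)C[C@@](O)(C(C)=C)[C@H]12
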